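**Retrosynthetic overview**

1. Target 31 ⇐ bis-MOM ether 30 ⇐ anti opening by chloride at the methyl carbon of the enantioenriched quinone epoxide 29 ⇐ catalytic asymmetric Weitz–Scheffer epoxidation of naphthoquinone 28 ⇐ Teuber oxidation of 1-naphthol 27.
2. Key disconnection in 27: the ring bond between C4 (the future carbonyl carbon on the side of the aromatic C5–H) and C3 (the future carbinol carbon). It is made by 6π electrocyclisation of an o-quinodimethane released by 4π opening of a benzocyclobutenolate built from benzocyclobutenone 22 and alkenyl iodide 11.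
3. Enabling feature: the strained four-membered ring of 22 (bicyclo[4.2.0]octatriene; C7 carbonyl and C8–H(OMe), fused to the benzene ring at C1/C6), with C7 on the ring carbon next to the MOM-oxygenated C5. After addition, the oxide on C7 triggers cleavage of the C7–C8 σ bond, and C8 and the alkenyl CH become the two ends of a hexatriene.
4. 22 ⇐ [2+2] of the aryne from iodo triflate 15 (phloroglucinol-derived) with ketene silyl acetal 18; 11 ⇐ hydrozirconation–iodination of enyne 9 ⇐ isosesquilavandulyl bromide 7 ⇐ methyl acetoacetate + geranyl bromide.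
5. Ring order: benzene ring (from 12) → cyclobutene ring (step 12) → six-membered carbocycle (step 13) → oxirane (step 15, opened in step 16).

Key step: step 13

Remark on names: isosesquilavandulyl = (4E)-5,9-dimethyl-2-(propan-2-ylidene)deca-4,8-dien-1-yl; MOM = methoxymethyl.

Assumption: the facial sense of the ion-pair epoxidation (step 15) is assigned on a trial run; the route is written for the cinchona salt that gives 29.

**Route**

Step 1
Reactants: 1 methyl acetoacetate; 2 geranyl bromide
Product: 3 methyl (4E)-2-acetyl-5,9-dimethyldeca-4,8-dienoate (racemic)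
Conditions: K2CO3, acetone, reflux (1 in excess)
Reagents that add atoms: none
Why: Acetoacetic ester C-alkylation (SN2 of the enolate on the primary allylic bromide), with excess 1 holding back dialkylation and the E alkene of 2 untouched.

Step 2
Reactants: 3 methyl (4E)-2-acetyl-5,9-dimethyldeca-4,8-dienoate
Product: 4 methyl (2Z,4E)-5,9-dimethyl-2-{1-[(trifluoromethanesulfonyl)oxy]ethylidene}deca-4,8-dienoate
Conditions: Tf2O, i-Pr2NEt, CH2Cl2, −78 → 0 °C
Reagents that add atoms: trifluoromethanesulfonic anhydride, O=S(=O)(OS(=O)(=O)C(F)(F)F)C(F)(F)F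
Why: O-sulfonylation of the β-keto ester enol (enol triflate formation); the Z isomer is drawn, but the geometry is without consequence because both β-substituents become methyl in step 3.

Step 3
Reactants: 4 enol triflate
Product: 5 methyl (4E)-5,9-dimethyl-2-(propan-2-ylidene)deca-4,8-dienoate
Conditions: MeMgBr, Fe(acac)3 (5 mol%), THF/NMP, −30 °C
Reagents that add atoms: methylmagnesium bromide, C[Mg]Br
Why: Iron-catalysed cross-coupling of an enol triflate with a Grignard reagent replaces OTf by methyl faster than the Grignard attacks the ester, and gives the tetrasubstituted alkene without an E/Z issue.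

Step 4
Reactants: 5 methyl (4E)-5,9-dimethyl-2-(propan-2-ylidene)deca-4,8-dienoate
Product: 6 (4E)-5,9-dimethyl-2-(propan-2-ylidene)deca-4,8-dien-1-ol (isosesquilavandulol)
Conditions: i-Bu2AlH (2.2 equiv), CH2Cl2, −78 → 0 °C; aq. Rochelle salt
Reagents that add atoms: none
Why: 1,2-Reduction of the α,β-unsaturated ester to the allylic alcohol by the aluminium hydride, which leaves the isolated alkenes alone.

Step 5
Reactants: 6 isosesquilavandulol
Product: 7 (5E)-3-(bromomethyl)-2,6,10-trimethylundeca-2,5,9-triene (isosesquilavandulyl bromide)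
Conditions: CBr4, PPh3, CH2Cl2, 0 °C
Reagents that add atoms: carbon tetrabromide, BrC(Br)(Br)Br
Why: Appel reaction, an SN2 displacement of the oxyphosphonium at the primary carbon under neutral conditions that spare the acid-sensitive polyene.

Step 6
Reactants: 7 isosesquilavandulyl bromide; 8 prop-1-yn-1-ylmagnesium bromide
Product: 9 (7E)-8,12-dimethyl-5-(propan-2-ylidene)trideca-7,11-dien-2-yne
Conditions: CuI (copper iodide, 10 mol%), THF, 0 → 25 °C
Reagents that add atoms: none
Why: Copper-catalysed substitution of the allylic bromide by the alkynyl Grignard reagent at the unhindered primary terminus (the SN2′ terminus is a fully substituted carbon) gives the skipped enyne.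

Step 7
Reactants: 9 enyne
Product: 11 (2E,7E)-2-iodo-8,12-dimethyl-5-(propan-2-ylidene)trideca-2,7,11-triene, via alkenylzirconocene chloride 10 (not isolated)
Conditions: Cp2Zr(H)Cl (1.5 equiv), THF, 25 → 45 °C; then I2, THF, 0 °C
Reagents that add atoms: iodine, II
Why: syn-Hydrozirconation of the alkyne, with excess hydride equilibrating the metal to the less hindered methyl-bearing carbon, then iodinolysis with retention gives the E 2-iodo-2-ene; tri- and tetrasubstituted alkenes are inert to Cp2Zr(H)Cl under these conditions.

Step 8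
Reactants: 12 phloroglucinol
Product: 13 3,5-bis(methoxymethoxy)phenol
Conditions: MOMCl (2.0 equiv), i-Pr2NEt, DMF, 0 °C; bis-ether separated from mono- and tris-ether
Reagents that add atoms: chloromethyl methyl ether, COCCl
Why: Statistical O-alkylation of the symmetric triol (Williamson-type acetal ether formation), in which every bis-ether is the same compound.

Step 9
Reactants: 13 3,5-bis(methoxymethoxy)phenol
Product: 14 2-iodo-3,5-bis(methoxymethoxy)phenol
Conditions: N-iodosuccinimide, CH2Cl2, −20 °C
Reagents that add atoms: N-iodosuccinimide, O=C1CCC(=O)N1I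
Why: Electrophilic aromatic iodination ortho to the free hydroxyl, the strongest activator, at the position between OH and OMOM, which is less encumbered than the one between two OMOM groups; any 4-iodo isomer is removed here.

Step 10
Reactants: 14 2-iodo-3,5-bis(methoxymethoxy)phenol
Product: 15 2-iodo-3,5-bis(methoxymethoxy)phenyl trifluoromethanesulfonate
Conditions: Tf2O, pyridine, CH2Cl2, 0 °C
Reagents that add atoms: trifluoromethanesulfonic anhydride, O=S(=O)(OS(=O)(=O)C(F)(F)F)C(F)(F)F
Why: O-Triflation of the phenol gives the ortho-iodoaryl triflate, a low-temperature aryne precursor.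

Step 11
Reactants: 16 methyl 2-methoxyacetate
Product: 18 tert-butyl[(1,2-dimethoxyethenyl)oxy]dimethylsilane, via lithium ester enolate 17 (not isolated)
Conditions: LiN(i-Pr)2, THF, −78 °C; then t-BuMe2SiCl, DMPU, −78 → 0 °C
Reagents that add atoms: tert-butyldimethylsilyl chloride, CC(C)(C)[Si](C)(C)Cl
Why: Ester enolate O-silylation gives the ketene silyl acetal, whose E/Z mixture is without consequence.

Step 12
Reactants: 15 2-iodo-3,5-bis(methoxymethoxy)phenyl trifluoromethanesulfonate; 18 ketene silyl acetal
Product: 22 8-methoxy-3,5-bis(methoxymethoxy)bicyclo[4.2.0]octa-1,3,5-trien-7-one, via aryllithium 19 (not isolated), via aryne 20 (not isolated), via silyl ketal cycloadduct 21 (not isolated)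
Conditions: n-BuLi, THF, −78 °C; then 46% aq. HF, MeCN, 0 °C
Reagents that add atoms: none
Why: Iodine–lithium exchange and loss of LiOTf give the aryne, and the nucleophilic carbon of the ketene silyl acetal attacks the aryne carbon remote from the neighbouring OMOM group (inductive control) in a stepwise [2+2], so the ketal carbon ends on the ring carbon next to C–OMOM and HF unmasks the ketone; the C8 stereocentre is racemic and is destroyed in step 13.

Step 13
Reactants: 11 (2E,7E)-2-iodo-8,12-dimethyl-5-(propan-2-ylidene)trideca-2,7,11-triene; 22 8-methoxy-3,5-bis(methoxymethoxy)bicyclo[4.2.0]octa-1,3,5-trien-7-one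
Product: 27 3-isosesquilavandulyl-6,8-bis(methoxymethoxy)-2-methylnaphthalen-1-ol, via alkenyllithium 23 (not isolated), via lithium cyclobutenolate 24 (not isolated), via o-quinodimethane 25 (not isolated), via lithium dihydronaphthalenolate 26 (not isolated)
Conditions: t-BuLi (2 equiv), Et2O, −78 °C; then 22, THF, −78 → 25 °C; H2O
Reagents that add atoms: none
Why: Iodine–lithium exchange gives alkenyllithium 23 with retention, which adds to the strained ketone of 22; the lithium alkoxide 24 then undergoes oxyanion-accelerated conrotatory 4π opening of the four-membered ring (release of cyclobutene strain) to the o-quinodimethane 25, the oxide rotating outward and the alkenyl group inward. Thermal disrotatory 6π electrocyclisation of the resulting hexatriene joins the exocyclic CH(OMe) carbon (the future carbonyl carbon on the aromatic C–H side) to the alkenyl CH carbon (the future carbinol carbon), closing the six-membered carbocycle (26), and loss of LiOMe aromatises it to the naphtholate. The closest known reaction type is the ring expansion of 1-alkenylbenzocyclobutenols to 1-naphthols, the benzo counterpart of the Moore rearrangement of 4-alkenylcyclobutenones. The only ring closed is the six-membered one, by 6π electrocyclic closure; the two sp3 centres formed in it are erased by the elimination, so no stereocentre has to be controlled here. The selectivity needed is regiochemical (methyl next to the oxygenated carbon peri to OMOM, side chain next to the new aromatic C–H): it is fixed by the constitution of 22 (carbonyl on the ring carbon next to C–OMOM, from step 12) and of 11 (metal on the methyl-bearing carbon), and the E geometry of 11 puts H, not the chain, inside the cyclising triene.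

Step 14
Reactants: 27 naphthol
Product: 28 2-isosesquilavandulyl-5,7-bis(methoxymethoxy)-3-methylnaphthalene-1,4-dione
Conditions: (KSO3)2NO (Fremy's salt), KH2PO4, acetone/H2O, 0 → 25 °C
Reagents that add atoms: potassium nitrosodisulfonate, [K+].[K+].[O]N(S(=O)(=O)[O-])S(=O)(=O)[O-]
Why: Teuber oxidation of a 1-naphthol with a free para position gives the 1,4-quinone by phenoxyl radical capture at C4, a mild radical process that leaves the isolated alkenes and the MOM ethers alone.

Step 15
Reactants: 28 naphthoquinone
Product: 29 (1aS,7aR)-7a-isosesquilavandulyl-3,5-bis(methoxymethoxy)-1a-methyl-1a,7a-dihydronaphtho[2,3-b]oxirene-2,7-dione (oxirane oxygen on the face that carries OH in the target)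
Conditions: 30% aq. H2O2, LiOH, N-(1-naphthylmethyl)quininium or N-(1-naphthylmethyl)quinidinium chloride (10 mol%, using the pseudoenantiomer that gives (1aS,7aR)-29), CHCl3, −10 °C
Reagents that add atoms: hydrogen peroxide, OO
Why: Weitz–Scheffer nucleophilic epoxidation under chiral ion-pair (phase-transfer) control, in which the hydroperoxide anion adds only to the electron-poor quinone C=C (the three isolated alkenes are inert to nucleophilic oxidants) and the cinchona cation selects the face, setting both oxirane stereocentres in one event.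

Step 16
Reactants: 29 quinone epoxide
Product: 30 (2S,3R)-3-chloro-2-hydroxy-2-isosesquilavandulyl-5,7-bis(methoxymethoxy)-3-methyl-2,3-dihydronaphthalene-1,4-dione
Conditions: HCl (2 M in Et2O), CH2Cl2, −40 → 0 °C
Reagents that add atoms: hydrogen chloride, Cl
Why: Acid-mediated anti opening of the oxirane by chloride at the methyl-bearing carbon, which lies α to the donor-deactivated (ortho/para-dioxygenated aryl) carbonyl and β to the stronger acceptor carbonyl, as in the general opening of α,β-epoxy ketones at the carbon remote from the stronger acceptor; inversion at the chloro carbon and retention at the carbinol carbon give the trans chlorohydrin.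

Step 17
Reactants: 30 bis-MOM chlorohydrin
Product: 31 (2S,3R)-3-chloro-2,5,7-trihydroxy-2-isosesquilavandulyl-3-methyl-2,3-dihydronaphthalene-1,4-dione (target)
Conditions: ZnBr2, n-PrSH, CH2Cl2, 0 °C
Reagents that add atoms: none
Why: Zinc-bromide-activated acetal exchange with propane-1-thiol removes both aryl MOM ethers within minutes under non-basic, non-protic conditions, so the base-labile trans chlorohydrin (epoxide re-closure) and the acid-labile polyene are spared.

**Compound list**

1 | methyl acetoacetate | COC(=O)CC(C)=O | starting material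
2 | geranyl bromide, (2E)-1-bromo-3,7-dimethylocta-2,6-diene | CC(C)=CCC/C(C)=C/CBr | starting material
3 | methyl (4E)-2-acetyl-5,9-dimethyldeca-4,8-dienoate (racemic) | COC(=O)C(C/C=C(\C)CCC=C(C)C)C(C)=O | intermediate
4 | methyl (2Z,4E)-5,9-dimethyl-2-{1-[(trifluoromethanesulfonyl)oxy]ethylidene}deca-4,8-dienoate | COC(=O)/C(C/C=C(\C)CCC=C(C)C)=C(/C)OS(=O)(=O)C(F)(F)F | intermediate
5 | methyl (4E)-5,9-dimethyl-2-(propan-2-ylidene)deca-4,8-dienoate | COC(=O)C(C/C=C(\C)CCC=C(C)C)=C(C)C | intermediate
6 | (4E)-5,9-dimethyl-2-(propan-2-ylidene)deca-4,8-dien-1-ol | OCC(C/C=C(\C)CCC=C(C)C)=C(C)C | intermediate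
7 | (5E)-3-(bromomethyl)-2,6,10-trimethylundeca-2,5,9-triene | BrCC(C/C=C(\C)CCC=C(C)C)=C(C)C | intermediate
8 | prop-1-yn-1-ylmagnesium bromide | CC#C[Mg]Br | starting material
9 | (7E)-8,12-dimethyl-5-(propan-2-ylidene)trideca-7,11-dien-2-yne | CC#CCC(C/C=C(\C)CCC=C(C)C)=C(C)C | intermediate
10 | chlorobis(cyclopentadienyl)[(2E,7E)-8,12-dimethyl-5-(propan-2-ylidene)trideca-2,7,11-trien-2-yl]zirconium (Zr cis to the vinyl H) | Cl[Zr](C1C=CC=C1)(C1C=CC=C1)/C(C)=C/CC(C/C=C(\C)CCC=C(C)C)=C(C)C | intermediate
11 | (2E,7E)-2-iodo-8,12-dimethyl-5-(propan-2-ylidene)trideca-2,7,11-triene | I/C(C)=C/CC(C/C=C(\C)CCC=C(C)C)=C(C)C | intermediate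
12 | phloroglucinol (benzene-1,3,5-triol) | Oc1cc(O)cc(O)c1 | starting material
13 | 3,5-bis(methoxymethoxy)phenol | COCOc1cc(O)cc(OCOC)c1 | intermediate
14 | 2-iodo-3,5-bis(methoxymethoxy)phenol | COCOc1cc(O)c(I)c(OCOC)c1 | intermediate
15 | 2-iodo-3,5-bis(methoxymethoxy)phenyl trifluoromethanesulfonate | COCOc1cc(OS(=O)(=O)C(F)(F)F)c(I)c(OCOC)c1 | intermediate
16 | methyl 2-methoxyacetate | COCC(=O)OC | starting material
17 | lithium 1,2-dimethoxyethen-1-olate (ester enolate of 16) | COC=C(OC)O[Li] | intermediate
18 | tert-butyl[(1,2-dimethoxyethenyl)oxy]dimethylsilane (E/Z mixture) | COC=C(OC)O[Si](C)(C)C(C)(C)C | intermediate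
19 | [4,6-bis(methoxymethoxy)-2-(trifluoromethanesulfonyloxy)phenyl]lithium | [Li]c1c(OS(=O)(=O)C(F)(F)F)cc(OCOC)cc1OCOC | intermediate
20 | 3,5-bis(methoxymethoxy)benzyne (1,2-didehydrobenzene) | COCOC1=CC(OCOC)=CC#C1 | intermediate
21 | tert-butyl{[7,8-dimethoxy-3,5-bis(methoxymethoxy)bicyclo[4.2.0]octa-1,3,5-trien-7-yl]oxy}dimethylsilane (racemic, diastereomer mixture) | COC1c2cc(OCOC)cc(OCOC)c2C1(OC)O[Si](C)(C)C(C)(C)C | intermediate
22 | 8-methoxy-3,5-bis(methoxymethoxy)bicyclo[4.2.0]octa-1,3,5-trien-7-one (racemic) | COC1C(=O)c2c(OCOC)cc(OCOC)cc12 | intermediate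
23 | [(7E)-8,12-dimethyl-5-(propan-2-ylidene)trideca-2,7,11-trien-2-yl]lithium, Li in the place of I of 11 (Li cis to the vinyl H) | [Li]/C(C)=C/CC(C/C=C(\C)CCC=C(C)C)=C(C)C | intermediate
24 | lithium 7-[(2E,7E)-8,12-dimethyl-5-(propan-2-ylidene)trideca-2,7,11-trien-2-yl]-8-methoxy-3,5-bis(methoxymethoxy)bicyclo[4.2.0]octa-1,3,5-trien-7-olate | [Li]OC1(/C(C)=C/CC(C/C=C(\C)CCC=C(C)C)=C(C)C)C(OC)c2cc(OCOC)cc(OCOC)c12 | intermediate
25 | o-quinodimethane from opening of the C7–C8 bond of 24 (exocyclic C(OLi)(alkenyl)= and =CH(OMe) on a cyclohexadiene) | [Li]OC(/C(C)=C/CC(C/C=C(\C)CCC=C(C)C)=C(C)C)=C1C(OCOC)=CC(OCOC)=CC1=COC | intermediate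
26 | lithium 3-isosesquilavandulyl-4-methoxy-6,8-bis(methoxymethoxy)-2-methyl-3,4-dihydronaphthalen-1-olate | [Li]OC1=C(C)C(CC(C/C=C(\C)CCC=C(C)C)=C(C)C)C(OC)c2cc(OCOC)cc(OCOC)c12 | intermediate
27 | 3-isosesquilavandulyl-6,8-bis(methoxymethoxy)-2-methylnaphthalen-1-ol | CC(C)=CCC/C(C)=C/CC(Cc1cc2cc(OCOC)cc(OCOC)c2c(O)c1C)=C(C)C | intermediate
28 | 2-isosesquilavandulyl-5,7-bis(methoxymethoxy)-3-methylnaphthalene-1,4-dione | CC(C)=CCC/C(C)=C/CC(CC1=C(C)C(=O)c2c(OCOC)cc(OCOC)cc2C1=O)=C(C)C | intermediate
29 | (1aS,7aR)-7a-isosesquilavandulyl-3,5-bis(methoxymethoxy)-1a-methyl-1a,7a-dihydronaphtho[2,3-b]oxirene-2,7-dione | CC(C)=CCC/C(C)=C/CC(C[C@]12O[C@]2(C)C(=O)c3c(OCOC)cc(OCOC)cc3C1=O)=C(C)C | intermediate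
30 | (2S,3R)-3-chloro-2-hydroxy-2-isosesquilavandulyl-5,7-bis(methoxymethoxy)-3-methyl-2,3-dihydronaphthalene-1,4-dione | CC(C)=CCC/C(C)=C/CC(C[C@]1(O)C(=O)c2cc(OCOC)cc(OCOC)c2C(=O)[C@]1(C)Cl)=C(C)C | intermediate
31 | (2S,3R)-3-chloro-2,5,7-trihydroxy-2-[(4E)-5,9-dimethyl-2-(propan-2-ylidene)deca-4,8-dien-1-yl]-3-methyl-2,3-dihydronaphthalene-1,4-dione (CNP0351608.1) | CC(C)=CCC/C(C)=C/CC(C[C@]1(O)C(=O)c2cc(O)cc(O)c2C(=O)[C@]1(C)Cl)=C(C)C | target

**Step count and risks**

Total step count: 17. Longest linear sequence: 12 steps (steps 1–7, then 13–17).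

Steps most likely to fail:

Step 15 (asymmetric epoxidation). What may go wrong: insufficient facial discrimination of the tetrasubstituted C=C flanked by two carbonyls by the chiral ion pair, or racemic background epoxidation at the interface outrunning the catalysed path. Fallback: reagent control in place of catalyst control. Setting out from 28, the oxidant becomes a stoichiometric enantiopure hydroperoxide, TADOOH (the hydroperoxide of TADDOL, in the (4R,5R) or (4S,5S) series as the trial run dictates), deprotonated with a catalytic amount of LiOH in THF at −30 °C. The chiral peroxide anion itself delivers the oxygen in a homogeneous Weitz–Scheffer epoxidation of the kind known for enones, TADDOL is recovered, and the route is rejoined at 29. No new compound arises.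

Step 16 (chloride opening). What may go wrong: chloride entering at the side-chain carbon (regioisomeric chlorohydrin), protonation of the tetra- and trisubstituted alkenes by HCl (hydrochlorination or cation–olefin cyclisation), or partial loss of the peri MOM group. Fallback: the order of events and the acid are changed. Setting out from 29, the MOM groups are exchanged for silyl groups with TMSOTf and 2,2′-bipyridyl in CH2Cl2 at 0 °C, which should give the bis(trimethylsilyl) ether of the epoxide F1. Aqueous work-up hydrolyses it to (1aS,7aR)-3,5-dihydroxy-7a-isosesquilavandulyl-1a-methyl-1a,7a-dihydronaphtho[2,3-b]oxirene-2,7-dione F2. F2 is then opened with LiCl and acetic acid in THF (buffered halohydrin formation), which arrives directly at target 31. The free para hydroxyl, a vinylogous acid, makes the adjacent carbonyl a still weaker acceptor and so strengthens the bias for C–O cleavage at the methyl carbon, and acetic acid is too weak to protonate the alkenes.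

Step 7 (hydrozirconation–iodination). What may go wrong: zirconium placed on C3 instead of C2 (regioisomeric iodide and hence a wrongly substituted naphthol), or isomerisation of the skipped enyne by the zirconium hydride. Fallback: the side chain is no longer carried through the alkenyl metal but attached after the ring expansion. Setting out from 22, commercial isopropenylmagnesium bromide (THF, −78 → 40 °C) should run the same cascade through the bromomagnesium cyclobutenolate F3, the o-quinodimethane F4 and the bromomagnesium dihydronaphthalenolate F5 to 6,8-bis(methoxymethoxy)-2-methylnaphthalen-1-ol F6. Teuber oxidation gives 6,8-bis(methoxymethoxy)-2-methylnaphthalene-1,4-dione F7. Diels–Alder reaction with cyclopentadiene masks the quinone C=C as the adduct F8. Its only enolisable position, the ring-fusion C–H next to the carbonyl on the aromatic C–H side, is alkylated with bromide 7 (KOt-Bu, THF) to give the alkylated adduct F9. Retro-Diels–Alder reaction in toluene at 110 °C releases cyclopentadiene and gives quinone 28, where the route is rejoined. This is the classical alkylation route to 2-methyl-3-alkyl naphthoquinones of the vitamin K type.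

Further compounds

F0 | step 15 | none | none
F1 | step 16 | (1aS,7aR)-7a-isosesquilavandulyl-1a-methyl-3,5-bis(trimethylsilyloxy)-1a,7a-dihydronaphtho[2,3-b]oxirene-2,7-dione | CC(C)=CCC/C(C)=C/CC(C[C@]12O[C@]2(C)C(=O)c3c(O[Si](C)(C)C)cc(O[Si](C)(C)C)cc3C1=O)=C(C)C
F2 | step 16 | (1aS,7aR)-3,5-dihydroxy-7a-isosesquilavandulyl-1a-methyl-1a,7a-dihydronaphtho[2,3-b]oxirene-2,7-dione | CC(C)=CCC/C(C)=C/CC(C[C@]12O[C@]2(C)C(=O)c3c(O)cc(O)cc3C1=O)=C(C)C
F3 | step 7 | bromomagnesium 8-methoxy-3,5-bis(methoxymethoxy)-7-(prop-1-en-2-yl)bicyclo[4.2.0]octa-1,3,5-trien-7-olate | Br[Mg]OC1(C(C)=C)C(OC)c2cc(OCOC)cc(OCOC)c12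
F4 | step 7 | o-quinodimethane from opening of the C7–C8 bond of F3 | Br[Mg]OC(C(C)=C)=C1C(OCOC)=CC(OCOC)=CC1=COC
F5 | step 7 | bromomagnesium 4-methoxy-6,8-bis(methoxymethoxy)-2-methyl-3,4-dihydronaphthalen-1-olate | Br[Mg]OC1=C(C)CC(OC)c2cc(OCOC)cc(OCOC)c12
F6 | step 7 | 6,8-bis(methoxymethoxy)-2-methylnaphthalen-1-ol | Cc1ccc2cc(OCOC)cc(OCOC)c2c1O
F7 | step 7 | 6,8-bis(methoxymethoxy)-2-methylnaphthalene-1,4-dione | CC1=CC(=O)c2cc(OCOC)cc(OCOC)c2C1=O
F8 | step 7 | 6,8-bis(methoxymethoxy)-9a-methyl-1,4,4a,9a-tetrahydro-1,4-methanoanthracene-9,10-dione (racemic endo adduct) | CC12C(=O)c3c(OCOC)cc(OCOC)cc3C(=O)C1C1C=CC2C1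
F9 | step 7 | 4a-isosesquilavandulyl-6,8-bis(methoxymethoxy)-9a-methyl-1,4,4a,9a-tetrahydro-1,4-methanoanthracene-9,10-dione (racemic) | CC12C(=O)c3c(OCOC)cc(OCOC)cc3C(=O)C1(CC(C/C=C(\C)CCC=C(C)C)=C(C)C)C1C=CC2C1
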